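The larch run answers the quick question in a few steps.

| flask | starting material | reagent | scavenger | remark | time |
|---|---|---|---|---|---|
| larch | 0.80 M | 0.80 M | 0.60 M | run made earlier |  |
| flask | 0.80 M | 0.800 M | 0.400 M |  | 10 d |

larch run (percent of the starting material charged)

| time / h | starting material / % | target / % |
|---|---|---|
| 1.50 | 91 | 0 |
| 5.00 | 68 | 0 |
| 8.00 | 55 | 6 |
| 12.0 | 44 | 3 |
| 20.0 | 29 | 8 |
| 25.0 | 20 | 11 |

(scatter of a reading: 1.5 percentage points)

* part of the starting material that has reacted at 10 d
* share of the unused reagent that is free and not bound as idle adduct, at 10 d

1. Conversion: the equal charges allow a second-order reading, in which the fraction left is one over one plus κ·t. The last larch reading gives κ = 0.160 /h and the first 0.0659 /h, so the remainder reckoned from the last is a low estimate; the effect of the scavenger charge is a guess, here none. About 2.54% of the charge should stay and 97.5% react.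

2. Late yield: between 12.0 h and 25.0 h in larch, target rose 8 percentage points while starting material fell 24 points. That gives s = 0.333, a reading carrying a scatter of 1.5 points in each value.

3. Binding is a guess. Suppose each target frees one released group, which scavenger takes and which otherwise ties reagent up as idle adduct. The scavenger cover, c(scavenger) / (s · c(starting material)), is then 1.50 for this flask. Above one, scavenger in this flask should outlast the group, with about 33.3% of its charge remaining, so bound reagent should be a small correction and the free share high.

The forecast, the hunch sent with the question, stands at 98% reacted and 50% free: “roughly half seems reasonable, with a wide range”.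

The flask gives 99.6% reacted and 99.9% free.

    target + released group → side product A (k = 9.80 × 10⁻⁶ /M/s)
    intermediate ⇌ target + released group (K = 1.30 M, k = 5.00 × 10⁻⁶ /s)
    scavenger + released group → scavenged by-product (k = 0.00290 /M/s)
    starting material + intermediate → side product B (k = 3.00 × 10⁻⁵ /M/s)
    starting material + reagent ⇌ intermediate (K = 16.0 /M, k = 2.70 × 10⁻⁵ /M/s)
    reagent + released group ⇌ idle adduct, settled at all times (K = 9.70 /M)

After 10.0 d in this flask, target stands at 36.9% and 26% of the scavenger remains. A neighbour flask with 0.24 M of scavenger, all else held, has a cover of 0.900, under one, so its scavenger should give out first. It does, with 0% remaining. That neighbour still reaches 99.5% reacted, but its idle adduct stands at 0.0266 M, and its free share of the unused reagent is 89.4%.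

All runs come from a simulation with constants of no real substance; the scatter is artificial.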